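**Assumption:** the stereodescriptor in the target SMILES corresponds to the (2R)-carbinol, and all planning is for that enantiomer. MOMCl, DMF and acetic acid are treated as reagents and are not numbered.

## Retrosynthetic overview

1. Glycybridin C ⇐ one-pot acidic removal of two MOM ethers and one acetate from the (R)-α-acetoxy ketone 15.
2. 15 ⇐ C(acyl)–Cα bond made by Rh-catalysed enantioselective aldehyde C–H activation (intermolecular hydroacylation) of Z-enol acetate 14 with salicylaldehyde 7; this step also sets the only stereocentre.
3. 7 ⇐ resorcinol, by MOM-directed lithiation/prenylation, then lithiation/formylation.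
4. 14 ⇐ 4-bromophenol, by ortho-C-prenylation, Sonogashira alkynylation and Ru-catalysed anti-Markovnikov addition of AcOH.
5. No ring is formed; both benzene rings are bought intact (resorcinol, 4-bromophenol).

## Route

### Fragment A (aldehyde)

**Step 1**
Reactants: 1, resorcinol
Product: 2, 1,3-bis(methoxymethoxy)benzene
Conditions: NaH (2.4 equiv), MOMCl (2.4 equiv), DMF, 0 °C → rt
Reagents that add atoms: chloromethyl methyl ether (MOMCl), COCCl
Why: Williamson-type O-alkylation of both phenoxides; MOM serves as protecting group and as the ortho-directing group for the next two steps.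

**Step 2**
Reactants: 2, 1,3-bis(methoxymethoxy)benzene; 3, prenyl bromide (1-bromo-3-methylbut-2-ene)
Product: 4, 1,3-bis(methoxymethoxy)-2-(3-methylbut-2-en-1-yl)benzene
Conditions: n-BuLi (1.1 equiv), THF, 0 °C → rt, 1.5 h; then CuBr·SMe2 (0.5 equiv), 3, −78 °C → rt
Reagents that add atoms: prenyl bromide (compound 3), CC(C)=CCBr
Why: Directed ortho-metalation at C2, the position flanked by both OMOM groups, followed by copper-mediated SN2 allylation, which gives the linear prenyl group.

**Step 3**
Reactants: 4
Product: 5, 2,4-bis(methoxymethoxy)-3-(3-methylbut-2-en-1-yl)benzaldehyde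
Conditions: n-BuLi (1.2 equiv), TMEDA (1.2 equiv), THF, −20 → 0 °C, 1 h; then DMF (2 equiv), 0 °C → rt; aq NH4Cl
Reagents that add atoms: N,N-dimethylformamide, CN(C)C=O
Why: Second directed ortho-metalation at the only remaining position ortho to an OMOM group (C4 and C6 are equivalent), then formylation of the aryllithium with DMF.

**Step 4**
Reactants: 5
Product: 6, 2,4-dihydroxy-3-(3-methylbut-2-en-1-yl)benzaldehyde
Conditions: 3 M aq HCl, THF/MeOH, 40 °C, 3–4 h; aqueous work-up
Reagents that add atoms: none
Why: Acid-catalysed acetal hydrolysis of aryl MOM ethers; mild temperature limits chroman formation from the ortho-prenyl phenol, and any dimethyl acetal reverts to the aldehyde on aqueous work-up.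

**Step 5**
Reactants: 6
Product: 7, 2-hydroxy-4-(methoxymethoxy)-3-(3-methylbut-2-en-1-yl)benzaldehyde
Conditions: MOMCl (1.05 equiv), K2CO3 (1.5 equiv), acetone, 0 °C → rt
Reagents that add atoms: chloromethyl methyl ether, COCCl
Why: Selective O-alkylation of the 4-OH, which is more acidic and not hydrogen-bonded; the 2-OH is chelated to the formyl group and stays free, as the hydroacylation requires.

### Fragment B (enol acetate)

**Step 6**
Reactants: 8, 4-bromophenol; 3, prenyl bromide
Product: 9, 4-bromo-2-(3-methylbut-2-en-1-yl)phenol
Conditions: NaH (1.1 equiv), toluene, 0 °C → rt; then 3 (1.0 equiv), rt, 16 h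
Reagents that add atoms: prenyl bromide (compound 3), CC(C)=CCBr
Why: Ortho-selective C-alkylation of a tightly ion-paired sodium phenoxide in a non-polar solvent; the para position is blocked by Br, and moderate yield is expected, with O-prenyl ether as by-product.

**Step 7**
Reactants: 9
Product: 10, 4-bromo-1-(methoxymethoxy)-2-(3-methylbut-2-en-1-yl)benzene
Conditions: MOMCl (1.5 equiv), i-Pr2NEt (2 equiv), CH2Cl2, 0 °C → rt
Reagents that add atoms: chloromethyl methyl ether, COCCl
Why: Standard phenol MOM protection; it uses the same protecting group as fragment A, so a single final deprotection is possible.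

**Step 8**
Reactants: 10; 11, ethynyltrimethylsilane
Product: 12, {[4-(methoxymethoxy)-3-(3-methylbut-2-en-1-yl)phenyl]ethynyl}trimethylsilane
Conditions: Pd(PhCN)2Cl2 (3 mol %), P(t-Bu)3·HBF4 (6 mol %), CuI (2 mol %), i-Pr2NH, dioxane, rt → 40 °C
Reagents that add atoms: ethynyltrimethylsilane (compound 11), C#C[Si](C)(C)C
Why: Sonogashira coupling; the bulky electron-rich phosphine allows oxidative addition of the electron-rich aryl bromide near room temperature, and the trisubstituted prenyl alkene is inert.

**Step 9**
Reactants: 12
Product: 13, 4-ethynyl-1-(methoxymethoxy)-2-(3-methylbut-2-en-1-yl)benzene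
Conditions: K2CO3 (0.3 equiv), MeOH/THF, rt, 1 h
Reagents that add atoms: none
Why: Base-mediated protodesilylation of the alkynyl-TMS group; the MOM ether is stable to base.

**Step 10**
Reactants: 13
Product: 14, (Z)-2-[4-(methoxymethoxy)-3-(3-methylbut-2-en-1-yl)phenyl]ethenyl acetate
Conditions: AcOH (1.3 equiv), [Ru(p-cymene)Cl2]2 (1 mol %), P(4-ClC6H4)3 (3 mol %), DMAP (4 mol %), toluene, 60 °C
Reagents that add atoms: acetic acid, CC(=O)O
Why: Ru-catalysed anti-Markovnikov hydro-acyloxylation of a terminal aryl alkyne via a Ru-vinylidene; carboxylate attack at the vinylidene α-carbon gives the Z-enol ester selectively.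

### Fragment union and endgame

**Step 11**
Reactants: 7, 2-hydroxy-4-(methoxymethoxy)-3-prenylbenzaldehyde (1.0 equiv); 14, Z-enol acetate (1.3 equiv)
Product: 15, (2R)-1-[2-hydroxy-4-(methoxymethoxy)-3-(3-methylbut-2-en-1-yl)phenyl]-3-[4-(methoxymethoxy)-3-(3-methylbut-2-en-1-yl)phenyl]-1-oxopropan-2-yl acetate
Conditions: [Rh(cod)OMe]2 (2.5 mol %), Josiphos-type bisphosphine (SL-J001 family, 5.5 mol %; the antipode that gives (R)-15 is fixed by an initial screen with chiral HPLC), 1,2-dichloroethane, 40–50 °C, Ar
Reagents that add atoms: none (the aldehyde C–H adds across the C=C with full atom economy)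
Why: Proposed new method: enantioselective Rh(I)-catalysed intermolecular hydroacylation of a β-aryl Z-enol ester by a salicylaldehyde. The Rh-phenoxide chelate undergoes aldehyde C–H oxidative addition to a decarbonylation-resistant acyl-Rh(III)-hydride; hydride is delivered to the benzylic carbon, so Rh sits on the O-bearing carbon, where the acetate C=O forms a five-membered chelate (the α-selectivity seen in Rh hydrogenation and hydroformylation of enol acetates). Stereoretentive C(acyl)–C(sp3) reductive elimination then forms the ketone and the stereocentre, with the chiral bisphosphine selecting the olefin face to give (R). The closest known reactions are chelation-directed Rh-catalysed hydroacylations of salicylaldehydes with homoallylic sulfides, 1,5-dienes and cyclopropenes; enol esters have not been used as the olefin partner.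

**Step 12**
Reactants: 15
Product: 16, Glycybridin C, (2R)-1-[2,4-dihydroxy-3-(3-methylbut-2-en-1-yl)phenyl]-2-hydroxy-3-[4-hydroxy-3-(3-methylbut-2-en-1-yl)phenyl]propan-1-one
Conditions: AcCl (10 equiv) in MeOH (HCl generated in situ, about 1.5 M), 0 °C → 30–35 °C, 8–12 h; NaHCO3 quench
Reagents that add atoms: none
Why: Acid-catalysed cleavage of both aryl MOM ethers and acid-catalysed transesterification (methanolysis) of the activated α-keto acetate in one pot; no bond to the stereocentre is broken, so the (R) configuration is retained, and non-basic conditions avoid enolisation of the α-hydroxy ketone.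

## Compound list

1 | resorcinol | Oc1cccc(O)c1 | starting material
2 | 1,3-bis(methoxymethoxy)benzene | COCOc1cccc(OCOC)c1 | intermediate
3 | prenyl bromide (1-bromo-3-methylbut-2-ene) | CC(C)=CCBr | starting material
4 | 1,3-bis(methoxymethoxy)-2-(3-methylbut-2-en-1-yl)benzene | COCOc1cccc(OCOC)c1CC=C(C)C | intermediate
5 | 2,4-bis(methoxymethoxy)-3-(3-methylbut-2-en-1-yl)benzaldehyde | COCOc1ccc(C=O)c(OCOC)c1CC=C(C)C | intermediate
6 | 2,4-dihydroxy-3-(3-methylbut-2-en-1-yl)benzaldehyde | Oc1ccc(C=O)c(O)c1CC=C(C)C | intermediate
7 | 2-hydroxy-4-(methoxymethoxy)-3-(3-methylbut-2-en-1-yl)benzaldehyde | COCOc1ccc(C=O)c(O)c1CC=C(C)C | intermediate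
8 | 4-bromophenol | Oc1ccc(Br)cc1 | starting material
9 | 4-bromo-2-(3-methylbut-2-en-1-yl)phenol | CC(C)=CCc1cc(Br)ccc1O | intermediate
10 | 4-bromo-1-(methoxymethoxy)-2-(3-methylbut-2-en-1-yl)benzene | COCOc1ccc(Br)cc1CC=C(C)C | intermediate
11 | ethynyltrimethylsilane | C#C[Si](C)(C)C | starting material
12 | {[4-(methoxymethoxy)-3-(3-methylbut-2-en-1-yl)phenyl]ethynyl}trimethylsilane | COCOc1ccc(C#C[Si](C)(C)C)cc1CC=C(C)C | intermediate
13 | 4-ethynyl-1-(methoxymethoxy)-2-(3-methylbut-2-en-1-yl)benzene | COCOc1ccc(C#C)cc1CC=C(C)C | intermediate
14 | (Z)-2-[4-(methoxymethoxy)-3-(3-methylbut-2-en-1-yl)phenyl]ethenyl acetate | CC(=O)O/C=C\c1ccc(OCOC)c(CC=C(C)C)c1 | intermediate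
15 | (2R)-1-[2-hydroxy-4-(methoxymethoxy)-3-prenylphenyl]-3-[4-(methoxymethoxy)-3-prenylphenyl]-1-oxopropan-2-yl acetate | CC(=O)O[C@H](Cc1ccc(OCOC)c(CC=C(C)C)c1)C(=O)c1ccc(OCOC)c(CC=C(C)C)c1O | intermediate
16 | Glycybridin C | CC(C)=CCc1cc(C[C@@H](O)C(=O)c2ccc(O)c(CC=C(C)C)c2O)ccc1O | target

## Summary

**Total steps:** 12 (fragment A: steps 1–5; fragment B: steps 6–10; union and deprotection: steps 11–12).

**Longest linear sequence:** 7 steps (either 1→5→11→12 or 6→10→11→12).

**Three steps most likely to fail**

1. **Step 11 (proposed new hydroacylation).** Risks are wrong regiochemistry (acyl delivered to the benzylic carbon), low ee, Z/E scrambling of the enol ester, or decarbonylation. Fallback with known chemistry: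
   - Convert bromide 10 to its Grignard reagent and open methyl (R)-glycidate at C3 under Cu catalysis, giving methyl (R)-3-aryl-lactate (configuration retained from the chiral pool).
   - Protect the alcohol as its MOM ether and convert the ester to the Weinreb amide.
   - Add the aryllithium from 4 (n-BuLi/TMEDA, as in step 3) at −78 °C to give the tris-MOM (R)-ketone, then deprotect with HCl/MeOH.

2. **Step 12 (global acidic deprotection).** Risks are chroman formation or HCl addition at the ortho-prenyl phenols, and incomplete acetate methanolysis. Fallback: switch to an acid-free protecting-group scheme.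
   - Carry the phenols as TIPS ethers (TIPSCl on 6 at the 4-OH and on 9).
   - Use chloroacetic acid in step 10 to give the enol chloroacetate.
   - Unmask with thiourea/NaHCO3 (removes chloroacetyl), then TBAF/AcOH (removes the silyl ethers).

3. **Step 10 (Ru-catalysed Z-selective anti-Markovnikov AcOH addition).** Risks are Markovnikov enol ester, alkyne dimerisation, or poor Z/E control. Fallback: build the enol acetate through the arylacetaldehyde.
   - Suzuki coupling of bromide 10 with (E)-2-ethoxyvinylboronic acid pinacol ester.
   - Mild hydrolysis of the enol ether to the arylacetaldehyde.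
   - O-acetylation of its enolate (Ac2O, Et3N, DMAP) and separation of the Z-isomer.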